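## Retrosynthetic overview

1. Last step: chelation-controlled cleavage of the 5-O-methyl group of 3'-hydroxy-5,6,7,2',4',5'-hexamethoxyflavone; no ring is formed.
2. Key disconnection C2–C1': chromone C2, normally the electrophilic (acyl-level, β-enone) carbon, is used as a carbanion. The 2-zincated 5,6,7-trimethoxychromone (an α-alkoxyvinyl, acyl-anion-type donor) is joined to the ipso carbon of 3-bromo-2,5,6-trimethoxyphenol, with its OH left free.
3. Ring order: the γ-pyranone ring is closed first on the bought A-ring acetophenone (enaminone route). The B ring is bought as an arene and only hydroxylated (ortho-lithiation, borylation, oxidation). The coupling joins two finished ring systems.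

Assumption: the target is achiral (no stereocentre, no hindered biaryl axis), so no stereochemistry has to be set; compounds 1 and 4 are taken as catalogue chemicals.

## Route

Step 1
Reactants: 1 1-(2-hydroxy-4,5,6-trimethoxyphenyl)ethan-1-one
Product: 3 5,6,7-trimethoxy-4H-chromen-4-one, via enaminone 2 (not isolated)
Conditions: DMF-DMA (2 equiv), toluene, 100 °C; then conc. HCl, CH2Cl2, 40 °C
Reagents that add atoms: N,N-dimethylformamide dimethyl acetal, COC(OC)N(C)C
Why: Condensation of the methyl ketone with the amide acetal gives the (E)-enaminone, and acid then triggers intramolecular oxa-Michael addition of the phenol and loss of dimethylamine (enaminone chromone synthesis), which closes the γ-pyranone ring with C2 left as C–H.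

Step 2
Reactants: 4 1-bromo-2,4,5-trimethoxybenzene
Product: 7 3-bromo-2,5,6-trimethoxyphenol, via aryllithium 5 (not isolated), via boronate 6 (not isolated)
Conditions: B(Oi-Pr)3 (1.5 equiv), LiTMP (1.2 equiv, from TMPH/n-BuLi), THF, −78 → −50 °C (in situ trap); then AcOH, 30% aq. H2O2, 0 °C → rt
Reagents that add atoms: hydrogen peroxide, OO
Why: Directed ortho-metalation: the proton between the 2- and 4-methoxy groups (further acidified by the meta bromine) is removed by the non-nucleophilic amide base without Br/Li exchange, the aryllithium is trapped as it forms by the borate (in situ quench, which forestalls halogen dance and aryne formation), and peroxide-induced 1,2-aryl shift (boronate oxidation) gives the phenol.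

Step 3
Reactants: 3 5,6,7-trimethoxy-4H-chromen-4-one; 7 3-bromo-2,5,6-trimethoxyphenol
Product: 9 2-(3-hydroxy-2,4,5-trimethoxyphenyl)-5,6,7-trimethoxy-4H-chromen-4-one, via chromenylzinc chloride 8 (not isolated)
Conditions: 3 (1.6 equiv), TMPZnCl·LiCl (1.7 equiv), THF, −30 → 25 °C; then 7 (1.0 equiv), Pd(OAc)2 (2 mol %), SPhos (4 mol %), THF, 50 °C
Reagents that add atoms: none
Why: C2–H, the most acidic proton of the chromone, is zincated selectively to an α-alkoxyvinyl (β-acylvinyl) zinc, i.e. an acyl-anion-type donor at the very carbon that is the electrophilic Michael/acyl terminus of a chromone, and this carbanion is joined to the electrophilic ipso carbon of the aryl bromide by Negishi cross-coupling, the Pd/SPhos cycle outrunning protonation of the zinc reagent by the free phenol.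

Step 4
Reactants: 9 2-(3-hydroxy-2,4,5-trimethoxyphenyl)-5,6,7-trimethoxy-4H-chromen-4-one
Product: 11 psiadiarabicin (5-hydroxy-2-(3-hydroxy-2,4,5-trimethoxyphenyl)-6,7-dimethoxy-4H-chromen-4-one), via bis(dichloroboryl) ether 10 (not isolated)
Conditions: BCl3 (1 M in CH2Cl2, 3 equiv), CH2Cl2, −78 → 0 °C; then H2O, rt
Reagents that add atoms: none
Why: Chelation-controlled Lewis-acid ether cleavage: boron bound to the C4 carbonyl activates only the peri 5-methoxy group through a six-membered chelate for chloride attack on its methyl group, the other five methoxy groups lack this assistance at 0 °C, and aqueous work-up frees both phenols.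

## Compound list

1 | 1-(2-hydroxy-4,5,6-trimethoxyphenyl)ethan-1-one | CC(=O)c1c(O)cc(OC)c(OC)c1OC | starting material
2 | (E)-3-(dimethylamino)-1-(2-hydroxy-4,5,6-trimethoxyphenyl)prop-2-en-1-one | CN(C)/C=C/C(=O)c1c(O)cc(OC)c(OC)c1OC | intermediate
3 | 5,6,7-trimethoxy-4H-chromen-4-one | O=c1ccoc2cc(OC)c(OC)c(OC)c12 | intermediate
4 | 1-bromo-2,4,5-trimethoxybenzene | COc1cc(OC)c(Br)cc1OC | starting material
5 | (3-bromo-2,5,6-trimethoxyphenyl)lithium | [Li]c1c(OC)c(Br)cc(OC)c1OC | intermediate
6 | diisopropyl (3-bromo-2,5,6-trimethoxyphenyl)boronate (formed as its lithium isopropoxide ate complex) | CC(C)OB(OC(C)C)c1c(OC)c(Br)cc(OC)c1OC | intermediate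
7 | 3-bromo-2,5,6-trimethoxyphenol | Oc1c(OC)c(Br)cc(OC)c1OC | intermediate
8 | chlorido(5,6,7-trimethoxy-4-oxo-4H-chromen-2-yl)zinc (LiCl complex) | Cl[Zn]c1cc(=O)c2c(OC)c(OC)c(OC)cc2o1 | intermediate
9 | 2-(3-hydroxy-2,4,5-trimethoxyphenyl)-5,6,7-trimethoxy-4H-chromen-4-one | COc1cc(-c2cc(=O)c3c(OC)c(OC)c(OC)cc3o2)c(OC)c(O)c1OC | intermediate
10 | 5,3'-bis-O-(dichloroboryl) derivative of the target (5-O–B chelated to C4=O) | COc1cc(-c2cc(=O)c3c(OB(Cl)Cl)c(OC)c(OC)cc3o2)c(OC)c(OB(Cl)Cl)c1OC | intermediate
11 | psiadiarabicin, 5-hydroxy-2-(3-hydroxy-2,4,5-trimethoxyphenyl)-6,7-dimethoxy-4H-chromen-4-one | COc1cc(-c2cc(=O)c3c(O)c(OC)c(OC)cc3o2)c(OC)c(O)c1OC | target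

## Count and risks

Total step count: 4. Longest linear sequence: 3 (1 → 3 → 9 → 11, or 4 → 7 → 9 → 11).

The three steps most likely to fail:

**Step 2 (site of deprotonation).** C6–H, flanked by bromine and a methoxy group, may compete with C3–H and lead to the regioisomeric phenol or to an aryne. Fallback: the route is left at compound 4, which is replaced by its bromine-free parent 1,2,4-trimethoxybenzene F1, so that the later OH is carried as a formyl group that steers the bromination. n-BuLi (THF, 0 °C) lithiates F1 only between the two methoxy groups to give (2,3,6-trimethoxyphenyl)lithium F2, and DMF then gives 2,3,6-trimethoxybenzaldehyde F3. NBS in MeCN brominates meta to the formyl group and para to the 2-methoxy group, giving 3-bromo-2,5,6-trimethoxybenzaldehyde F4. mCPBA (Baeyer–Villiger/Dakin oxidation) gives 3-bromo-2,5,6-trimethoxyphenyl formate F5, and K2CO3/MeOH brings the sequence back to the route at compound 7.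

**Step 3 (key coupling).** The free phenol may protonate zinc reagent 8 faster than the hindered, electron-rich bromide undergoes oxidative addition. Fallback: it sets out from compound 7, which is masked with MOMCl/i-Pr2NEt as 1-bromo-2,4,5-trimethoxy-3-(methoxymethoxy)benzene F6. Negishi coupling of F6 with zinc reagent 8 under the step 3 catalyst gives 5,6,7-trimethoxy-2-[2,4,5-trimethoxy-3-(methoxymethoxy)phenyl]-4H-chromen-4-one F7. HCl in MeOH (50 °C) removes the acetal and returns to the route at compound 9.

**Step 4 (selectivity of demethylation).** The 3'-O–BCl2 group formed from the free phenol could assist cleavage of the neighbouring 2'- or 4'-methoxy group, and the 6-methoxy group could follow the 5-methoxy group. Fallback: it sets out from compound 9, which is acetylated (Ac2O, pyridine, DMAP) to 2,5,6-trimethoxy-3-(5,6,7-trimethoxy-4-oxo-4H-chromen-2-yl)phenyl acetate F8, so that the B ring carries no boron-binding oxygen. BCl3 (CH2Cl2, −78 → 0 °C) then gives the 5-O-dichloroboryl chelate F9 and, after aqueous work-up, 3-(5-hydroxy-6,7-dimethoxy-4-oxo-4H-chromen-2-yl)-2,5,6-trimethoxyphenyl acetate F10. K2CO3/MeOH (rt) removes the acetate and arrives at compound 11.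

## Further compounds

F1 | step 2 | 1,2,4-trimethoxybenzene | COc1ccc(OC)c(OC)c1
F2 | step 2 | (2,3,6-trimethoxyphenyl)lithium | [Li]c1c(OC)ccc(OC)c1OC
F3 | step 2 | 2,3,6-trimethoxybenzaldehyde | O=Cc1c(OC)ccc(OC)c1OC
F4 | step 2 | 3-bromo-2,5,6-trimethoxybenzaldehyde | O=Cc1c(OC)c(Br)cc(OC)c1OC
F5 | step 2 | 3-bromo-2,5,6-trimethoxyphenyl formate | O=COc1c(OC)c(Br)cc(OC)c1OC
F6 | step 3 | 1-bromo-2,4,5-trimethoxy-3-(methoxymethoxy)benzene | COCOc1c(OC)c(Br)cc(OC)c1OC
F7 | step 3 | 5,6,7-trimethoxy-2-[2,4,5-trimethoxy-3-(methoxymethoxy)phenyl]-4H-chromen-4-one | COCOc1c(OC)c(-c2cc(=O)c3c(OC)c(OC)c(OC)cc3o2)cc(OC)c1OC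
F8 | step 4 | 2,5,6-trimethoxy-3-(5,6,7-trimethoxy-4-oxo-4H-chromen-2-yl)phenyl acetate | CC(=O)Oc1c(OC)c(-c2cc(=O)c3c(OC)c(OC)c(OC)cc3o2)cc(OC)c1OC
F9 | step 4 | 3-[5-(dichloroboryloxy)-6,7-dimethoxy-4-oxo-4H-chromen-2-yl]-2,5,6-trimethoxyphenyl acetate | CC(=O)Oc1c(OC)c(-c2cc(=O)c3c(OB(Cl)Cl)c(OC)c(OC)cc3o2)cc(OC)c1OC
F10 | step 4 | 3-(5-hydroxy-6,7-dimethoxy-4-oxo-4H-chromen-2-yl)-2,5,6-trimethoxyphenyl acetate | CC(=O)Oc1c(OC)c(-c2cc(=O)c3c(O)c(OC)c(OC)cc3o2)cc(OC)c1OC
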